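## Analysis of the target

The target (18) is a diaryl ether of two benzoic acids and has no stereocentre, so every difficulty is constitutional. Ring A is numbered C1 to C6: methoxy on C1, hydrogen on C2, carboxyl on C3, the ether oxygen on C4, a free hydroxyl on C5 and chlorine on C6. Ring B (C1' to C6') is a 2-hydroxy-4-methylbenzoic acid whose C6' carries the ether oxygen. The ether bond is flanked by three ortho substituents (C3 carboxyl and C5 hydroxyl on ring A, C1' carboxyl on ring B), which makes a late aryl–oxygen coupling unattractive. Ring A is pentasubstituted. Its chlorine sits between two oxygens, a position that direct chlorination of a resorcinol does not favour, and those two oxygens must be told apart, one as a methyl ether and one as a free phenol. Sensitive points are the aryl chloride (reductive loss), the two ortho-oxygenated benzoic acids (decarboxylation in hot acid) and the diaryl ether next to a phenoxide (Smiles-type scrambling under strong base). The strategy rests on reading C1(O)–C6(Cl)–C5(O) as a 2-chlororesorcinol, the aromatised form of a 2,2-dichlorocyclohexane-1,3-dione in which C3 and C4 are still sp3 carbons. Ring A can then be made by annulation, the ether bond by simple alkylation of ring B, and the chlorine placed by enol chemistry. The ring B carboxyl can reach only the C5 oxygen in a seven-membered lactone, which gives the handle for distinguishing the two ring A hydroxyls.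

## Retrosynthetic reasoning

**18 from 17.** The C5–O acyl bond is cut last in the forward sense. The target is the hydrolysis product of depsidone 17, in which the ring B carboxyl is esterified by the C5 oxygen. Keeping this lactone to the end means the C5 hydroxyl and the ring B acid are protected by each other and are released together.

**17 from 16.** The ring B phenol is traced back to its benzyl ether 16. The benzyl group is needed through the base and alkylation steps and is removed by a Lewis acid method, chosen because it does not endanger the aryl chloride.

**16 from 15.** The C3 carboxyl is taken back to the aldehyde of 15. An aldehyde (and before it an acetal) at C3 is what the annulation can tolerate; an ester there would acidify C3 and allow loss of the aryloxy group from C4.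

**15 from 14.** The C1–O–CH3 bond is cut. In 14 the C1 hydroxyl is the only free phenol, because C5–OH is locked in the lactone and the ring B oxygen is benzylated, so the methylation needs no selectivity of its own.

**14 from 13.** The lactone C–O bond is cut to give hydroxy acid 13. Only the C5 hydroxyl is ortho to the ether oxygen, so only it can close the seven-membered ring. This is how the otherwise similar oxygens on C1 and C5 are differentiated.

**13 from 11 via 12.** Ring A is dearomatised. The chlororesorcinol is the dehydrochlorination product of 2,2-dichloro-1,3-dione 11. One chlorine stays on C6 and the other supplies the oxidation level. Arene 12 is the first aromatic compound; it still carries the acetal and the tert-butyl ester, and both are removed by acid on the way to 13.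

**11 from 10.** Both C6–Cl bonds are cut. C6 is the carbon between the two carbonyls of dione 10 and is its most nucleophilic position, so the site of chlorination is fixed by the dione and not by arene directing effects.

**10 from 5 and 8 (via 9).** This is the key disconnection. The C3–C4 and C5–C6 bonds of the saturated ring are cut. That leads to aryloxyacetate 5, whose CH2 becomes C4 and whose ester carbon becomes C5, and to enone 8, which supplies C3, C2, C1 and C6 and carries the C3 carbon substituent as an acetal. Forward, a conjugate addition followed by a Claisen closure through open-chain keto ester 9 makes the ring in one operation. Cutting here turns the crowded diaryl ether into an alkyl aryl ether that already exists in 5.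

**5 from 3 and 4; 3 from 2; 2 from 1.** The O–CH2 bond of 5 is cut to phenol 3 and bromo ester 4. Phenol 3 is the monobenzyl ether of the symmetrical diol 2, which is the tert-butyl ester of commercially available acid 1. The tert-butyl ester is chosen so that the ring B carbonyl is a poor acceptor during the annulation and can later be unmasked by acid without touching the benzyl ether.

**8 from 6 and 7.** The C=C bond of 8 is cut to aldehyde 6 and stabilised ylide 7, an olefination that gives the E-enone directly.

## Alternatives that were turned down

**Alternative 1:** Both carboxyl carbons are traced back to the two alkene carbons of 4-(benzyloxy)-3-chloro-2,9-dimethoxy-7-methyldibenzo[b,f]oxepine A2, which would be cleaved oxidatively and oxidised further to the diacid.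
- **Key step:** A2 would come from racemic [4-(benzyloxy)-3-chloro-2,8-dimethoxy-6-methyl-9H-xanthen-9-yl]methanol A1. After activation of its hydroxyl, ionisation at the exocyclic carbon with a 1,2-aryl shift from C9 expands the pyran ring to the oxepine.
- **For:** Migration of either aryl group gives the same oxepine, so the key step has no regiochemical question. Electron-rich aryl groups migrate readily, and one oxidative operation reveals both acids. On cleanness of the key step this plan is stronger than a Michael–Claisen sequence that must beat competing enolate pathways.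
- **Against:** A1 already contains the complete tri-ortho-substituted ether and the chlorine between two oxygens. Both have to be made beforehand by xanthone-type chemistry on a crowded chlororesorcinol, so the ring expansion solves neither hard problem. Two carbons are added at a low oxidation level and then oxidised by alkene scission next to electron-rich rings. The ring B oxygen arrives as a methyl ether that must be cleaved beside the ring A methoxy group.
- **Comparison:** The chosen strategy offers the ether bond by plain alkylation and the chlorine position through a 1,3-dione, at the price of a less certain key step.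

**Alternative 2:** Ring B is disconnected at two ring bonds to a pyrone and a two-carbon partner.
- **Key step:** Methyl 4-[2-(benzyloxy)-3-chloro-4-methoxy-6-(methoxycarbonyl)phenoxy]-6-methyl-2-oxo-2H-pyran-3-carboxylate A3 would be heated with 1,1-dimethoxyethene A4. A [4+2] addition, decarboxylative retro-[4+2] of the lactone bridge and loss of one methoxy group as the alcohol would give methyl 2-[2-(benzyloxy)-3-chloro-4-methoxy-6-(methoxycarbonyl)phenoxy]-6-methoxy-4-methylbenzoate A5.
- **For:** The polarised diene and dienophile make the cycloaddition regiospecific, the sequence is convergent, and it creates no stereocentres that must be erased. On convergence it is stronger than the chosen, largely linear route.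
- **Against:** Ring B is the easy half, since compound 1 is commercially available with exactly this substitution. The ring A phenol with its chlorine pattern must still be made by aromatic substitution and then attached as a di-ortho-substituted nucleophile to C4 of the pyrone. A5 carries a ring B methyl ether and two methyl esters that need selective removal.
- **Comparison:** The chosen strategy spends its key step on ring A, where the substitution problem lies.

**Alternative 3:** Ring B is again built de novo, this time by a thermal benzannulation.
- **Key step:** 3-Methylcyclobut-2-en-1-one A6 and the aryl alkynyl ether 2-[3-(benzyloxy)-4-chloro-2-({3-[(tert-butyldimethylsilyl)oxy]prop-1-yn-1-yl}oxy)-5-methoxyphenyl]-1,3-dioxolane A7 would be heated in toluene. Electrocyclic opening of A6 to its ketene form, [2+2] addition to the alkyne, a second ring opening and 6π closure would give 3-[2-(benzyloxy)-3-chloro-6-(1,3-dioxolan-2-yl)-4-methoxyphenoxy]-2-{[(tert-butyldimethylsilyl)oxy]methyl}-5-methylphenol A8.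
- **For:** The ring B phenol emerges free and in the right place, the conditions are neutral, and the plan is convergent. On protecting-group economy for that hydroxyl it is stronger than the chosen route, which carries a benzyl ether through eight steps.
- **Against:** A7 is an alkynyl ether of a di-ortho-substituted phenol and would need strong-base alkyne chemistry next to an aryl chloride. Aryloxyalkynes are less electron-rich than alkoxyalkynes, so the ketene cycloaddition should be slow. Both carboxyl carbons arrive at low oxidation level, which adds two deprotections and two oxidations. The chlorine pattern of ring A is again left to classical aromatic chemistry.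
- **Comparison:** The chosen strategy answers that last point directly and keeps both carboxyl carbons at or one step from the acid level.

Key step: step 5

Remark: the 1,3-diones 10 and 11 are written as diketo tautomers; 10 should exist largely as its enol, which does not change the route.

## Route

Step 1
Reactants: 1 2,6-dihydroxy-4-methylbenzoic acid
Product: 2 tert-butyl 2,6-dihydroxy-4-methylbenzoate
Conditions: Cl3CC(=NH)O-t-Bu (2.5 equiv), THF–CH2Cl2, rt
Reagents that add atoms: tert-butyl 2,2,2-trichloroacetimidate, CC(C)(C)OC(=N)C(Cl)(Cl)Cl
Why: The strongly acidic acid 1 protonates the imidate and the tert-butyl cation–carboxylate pair collapses to the ester (trichloroacetimidate esterification); without an added Lewis acid the phenols should not be alkylated, and room temperature avoids decarboxylation.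

Step 2
Reactants: 2 tert-butyl 2,6-dihydroxy-4-methylbenzoate
Product: 3 tert-butyl 2-(benzyloxy)-6-hydroxy-4-methylbenzoate
Conditions: BnBr (1.05 equiv), K2CO3, acetone, rt to 40 °C
Reagents that add atoms: benzyl bromide, BrCc1ccccc1
Why: Williamson etherification of a symmetrical diol; after the first benzylation the remaining hydroxyl is held in a hydrogen bond to the ester carbonyl and reacts much more slowly, so one equivalent of halide should stop at the monoether.

Step 3
Reactants: 3 tert-butyl 2-(benzyloxy)-6-hydroxy-4-methylbenzoate, 4 methyl bromoacetate
Product: 5 tert-butyl 2-(benzyloxy)-6-(2-methoxy-2-oxoethoxy)-4-methylbenzoate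
Conditions: K2CO3, DMF, 60 °C
Reagents that add atoms: none
Why: Williamson alkylation of the chelated phenol by the reactive α-bromo ester under more forcing conditions; K2CO3 is too weak to deprotonate the new OCH2 group, so no Dieckmann closure onto the ring B ester is expected here.

Step 4
Reactants: 6 2,2-dimethoxyacetaldehyde, 7 1-(triphenylphosphoranylidene)propan-2-one
Product: 8 (E)-5,5-dimethoxypent-3-en-2-one
Conditions: CH2Cl2, rt (aldehyde used as its commercial aqueous solution)
Reagents that add atoms: none
Why: Wittig olefination with a ketone-stabilised ylide, which should give the E-alkene; the neutral conditions leave the acetal untouched.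

Step 5
Reactants: 5 tert-butyl 2-(benzyloxy)-6-(2-methoxy-2-oxoethoxy)-4-methylbenzoate, 8 (E)-5,5-dimethoxypent-3-en-2-one
Product: 10 tert-butyl 2-(benzyloxy)-6-{[2-(dimethoxymethyl)-4,6-dioxocyclohexyl]oxy}-4-methylbenzoate (diastereomer mixture), via open-chain Michael keto ester 9 (not isolated)
Conditions: 8 (1.5 equiv), t-BuOK (2 equiv, added slowly), THF, −30 °C to rt; then AcOH
Reagents that add atoms: none
Why: tert-Butoxide deprotonates the aryloxyacetate CH2 of 5 and the ester enolate adds 1,4 to enone 8 at the carbon remote from the ketone, forming C3–C4 and giving keto ester 9 as its ketone enolate. Proton exchange moves the charge to the methyl group of the ketone, and this enolate acylates on the methyl ester carbonyl in a 6-exo-trig Claisen (Dieckmann-type) closure that forms C5–C6 and ring A as a cyclohexane-1,3-dione. Loss of methoxide and deprotonation of the dione to its delocalised enolate make the sequence irreversible and consume one equivalent of base. The closest known reaction type is the base-mediated Michael–Claisen annulation of malonate and arylacetate enolates with methyl vinyl ketones to cyclohexane-1,3-diones. The two new sp3 centres C3 and C4 form as a mixture and need no control, since both become aromatic carbons in step 7. The step needs 1,4- over 1,2-addition, which a stabilised enolate under reversible conditions favours, and closure through the methyl enolate only, which ring size enforces because the internal enolate could close only a four-membered ring. It also needs the enolate of 5 to add to 8 faster than it attacks its own ring B ester; that ester is a tert-butyl ester flanked by two ortho oxygens, and the enone is present from the start so that the enolate is trapped as it forms. The acetal on C3 cannot stabilise a carbanion, so the aryloxy group on C4 has no β-elimination pathway.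

Step 6
Reactants: 10 tert-butyl 2-(benzyloxy)-6-{[2-(dimethoxymethyl)-4,6-dioxocyclohexyl]oxy}-4-methylbenzoate
Product: 11 tert-butyl 2-(benzyloxy)-6-{[3,3-dichloro-6-(dimethoxymethyl)-2,4-dioxocyclohexyl]oxy}-4-methylbenzoate (diastereomer mixture)
Conditions: NCS (2.1 equiv), MeCN, 0 °C to rt
Reagents that add atoms: N-chlorosuccinimide, O=C1CCC(=O)N1Cl
Why: Electrophilic α-chlorination of a 1,3-dicarbonyl: the enol carbon C6 is by far the most nucleophilic site and is chlorinated twice, while the ester-deactivated ring B, the acetal and the tert-butyl ester should not react with NCS under neutral conditions.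

Step 7
Reactants: 11 tert-butyl 2-(benzyloxy)-6-{[3,3-dichloro-6-(dimethoxymethyl)-2,4-dioxocyclohexyl]oxy}-4-methylbenzoate
Product: 13 2-(benzyloxy)-6-(3-chloro-6-formyl-2,4-dihydroxyphenoxy)-4-methylbenzoic acid, via chlororesorcinol acetal tert-butyl ester 12 (not isolated)
Conditions: HCl (dioxane, cat.), DMF, 70 °C; then CF3CO2H–CH2Cl2–H2O, rt
Reagents that add atoms: water, O
Why: Known aromatisation of 2,2-dichlorocyclohexane-1,3-diones: an acid-catalysed shift of one chlorine from C6 to an α' carbon (C2 or C4) through the enol, elimination of HCl across the bond to C3 and tautomerisation should give the 2-chlororesorcinol with chlorine fixed on C6 and the ether on C4 intact. The acetal is kept under anhydrous conditions until ring A is aromatic so that no enolisable aldehyde sits next to C4; aqueous CF3CO2H then hydrolyses the acetal to the aldehyde and cleaves the tert-butyl ester, while the benzyl ether survives at room temperature.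

Step 8
Reactants: 13 2-(benzyloxy)-6-(3-chloro-6-formyl-2,4-dihydroxyphenoxy)-4-methylbenzoic acid
Product: 14 1-(benzyloxy)-9-chloro-8-hydroxy-3-methyl-11-oxo-11H-dibenzo[b,e][1,4]dioxepine-6-carbaldehyde
Conditions: DCC, DMAP (cat.), CH2Cl2 (0.01 M), rt
Reagents that add atoms: none
Why: Carbodiimide (Steglich-type) lactonisation of a 2-(2-hydroxyaryloxy)benzoic acid: only the C5 hydroxyl, ortho to the ether oxygen, can reach the activated ring B carboxyl and close the seven-membered depsidone lactone, whereas the C1 hydroxyl could react only between molecules, which high dilution suppresses.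

Step 9
Reactants: 14 1-(benzyloxy)-9-chloro-8-hydroxy-3-methyl-11-oxo-11H-dibenzo[b,e][1,4]dioxepine-6-carbaldehyde
Product: 15 1-(benzyloxy)-9-chloro-8-methoxy-3-methyl-11-oxo-11H-dibenzo[b,e][1,4]dioxepine-6-carbaldehyde
Conditions: MeI, K2CO3, acetone, rt
Reagents that add atoms: iodomethane, CI
Why: Williamson methylation of the only free phenol (the C1 oxygen, position 8 of the depsidone); the C5 oxygen is held in the lactone and the ring B oxygen is benzylated, and anhydrous carbonate in acetone should not open the aryl lactone.

Step 10
Reactants: 15 1-(benzyloxy)-9-chloro-8-methoxy-3-methyl-11-oxo-11H-dibenzo[b,e][1,4]dioxepine-6-carbaldehyde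
Product: 16 1-(benzyloxy)-9-chloro-8-methoxy-3-methyl-11-oxo-11H-dibenzo[b,e][1,4]dioxepine-6-carboxylic acid
Conditions: NaClO2, NaH2PO4, 2-methylbut-2-ene, t-BuOH–THF–H2O, rt
Reagents that add atoms: sodium chlorite, [Na+].[O-]Cl=O
Why: Pinnick oxidation converts the aryl aldehyde to the acid under buffered conditions that leave the lactone, the ethers and the aryl chloride untouched; the alkene traps the hypochlorous acid that could otherwise chlorinate the electron-rich rings.

Step 11
Reactants: 16 1-(benzyloxy)-9-chloro-8-methoxy-3-methyl-11-oxo-11H-dibenzo[b,e][1,4]dioxepine-6-carboxylic acid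
Product: 17 9-chloro-1-hydroxy-8-methoxy-3-methyl-11-oxo-11H-dibenzo[b,e][1,4]dioxepine-6-carboxylic acid
Conditions: BCl3 (4 equiv), C6HMe5 (3 equiv), CH2Cl2, −78 °C; then H2O
Reagents that add atoms: none
Why: Lewis acid cleavage of an aryl benzyl ether by BCl3, assisted by chelation to the neighbouring lactone carbonyl, with pentamethylbenzene trapping the benzyl cation; at −78 °C the unchelated methyl ether on ring A should survive, and unlike hydrogenolysis the method does not put the aryl chloride at risk.

Step 12
Reactants: 17 9-chloro-1-hydroxy-8-methoxy-3-methyl-11-oxo-11H-dibenzo[b,e][1,4]dioxepine-6-carboxylic acid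
Product: 18 2-(2-carboxy-3-hydroxy-5-methylphenoxy)-4-chloro-3-hydroxy-5-methoxybenzoic acid
Conditions: LiOH (6 equiv), THF–H2O, rt to 40 °C; then 1 M HCl
Reagents that add atoms: lithium hydroxide, [Li+].[OH-]
Why: Saponification of the aryl ester lactone releases the ring B carboxylate and the C5 phenoxide, and acidification should give the target; the mild temperature avoids decarboxylation of the ortho-oxygenated acids and Smiles rearrangement of the diaryl ether.

## Compound list

1 | 2,6-dihydroxy-4-methylbenzoic acid | O=C(O)c1c(O)cc(C)cc1O | starting material
2 | tert-butyl 2,6-dihydroxy-4-methylbenzoate | CC(C)(C)OC(=O)c1c(O)cc(C)cc1O | intermediate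
3 | tert-butyl 2-(benzyloxy)-6-hydroxy-4-methylbenzoate | CC(C)(C)OC(=O)c1c(O)cc(C)cc1OCc1ccccc1 | intermediate
4 | methyl bromoacetate | COC(=O)CBr | starting material
5 | tert-butyl 2-(benzyloxy)-6-(2-methoxy-2-oxoethoxy)-4-methylbenzoate | COC(=O)COc1cc(C)cc(OCc2ccccc2)c1C(=O)OC(C)(C)C | intermediate
6 | 2,2-dimethoxyacetaldehyde | COC(OC)C=O | starting material
7 | 1-(triphenylphosphoranylidene)propan-2-one | CC(=O)C=P(c1ccccc1)(c1ccccc1)c1ccccc1 | starting material
8 | (E)-5,5-dimethoxypent-3-en-2-one | CC(=O)/C=C/C(OC)OC | intermediate
9 | tert-butyl 2-(benzyloxy)-6-{[3-(dimethoxymethyl)-1-methoxy-1,5-dioxohexan-2-yl]oxy}-4-methylbenzoate (diastereomer mixture) | COC(=O)C(Oc1cc(C)cc(OCc2ccccc2)c1C(=O)OC(C)(C)C)C(CC(C)=O)C(OC)OC | intermediate (not isolated)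
10 | tert-butyl 2-(benzyloxy)-6-{[2-(dimethoxymethyl)-4,6-dioxocyclohexyl]oxy}-4-methylbenzoate (diastereomer mixture) | COC(OC)C1CC(=O)CC(=O)C1Oc1cc(C)cc(OCc2ccccc2)c1C(=O)OC(C)(C)C | intermediate
11 | tert-butyl 2-(benzyloxy)-6-{[3,3-dichloro-6-(dimethoxymethyl)-2,4-dioxocyclohexyl]oxy}-4-methylbenzoate (diastereomer mixture) | COC(OC)C1CC(=O)C(Cl)(Cl)C(=O)C1Oc1cc(C)cc(OCc2ccccc2)c1C(=O)OC(C)(C)C | intermediate
12 | tert-butyl 2-(benzyloxy)-6-[3-chloro-6-(dimethoxymethyl)-2,4-dihydroxyphenoxy]-4-methylbenzoate | COC(OC)c1cc(O)c(Cl)c(O)c1Oc1cc(C)cc(OCc2ccccc2)c1C(=O)OC(C)(C)C | intermediate (not isolated)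
13 | 2-(benzyloxy)-6-(3-chloro-6-formyl-2,4-dihydroxyphenoxy)-4-methylbenzoic acid | O=Cc1cc(O)c(Cl)c(O)c1Oc1cc(C)cc(OCc2ccccc2)c1C(=O)O | intermediate
14 | 1-(benzyloxy)-9-chloro-8-hydroxy-3-methyl-11-oxo-11H-dibenzo[b,e][1,4]dioxepine-6-carbaldehyde | O=Cc1cc(O)c(Cl)c2c1Oc1cc(C)cc(OCc3ccccc3)c1C(=O)O2 | intermediate
15 | 1-(benzyloxy)-9-chloro-8-methoxy-3-methyl-11-oxo-11H-dibenzo[b,e][1,4]dioxepine-6-carbaldehyde | O=Cc1cc(OC)c(Cl)c2c1Oc1cc(C)cc(OCc3ccccc3)c1C(=O)O2 | intermediate
16 | 1-(benzyloxy)-9-chloro-8-methoxy-3-methyl-11-oxo-11H-dibenzo[b,e][1,4]dioxepine-6-carboxylic acid | OC(=O)c1cc(OC)c(Cl)c2c1Oc1cc(C)cc(OCc3ccccc3)c1C(=O)O2 | intermediate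
17 | 9-chloro-1-hydroxy-8-methoxy-3-methyl-11-oxo-11H-dibenzo[b,e][1,4]dioxepine-6-carboxylic acid | OC(=O)c1cc(OC)c(Cl)c2c1Oc1cc(C)cc(O)c1C(=O)O2 | intermediate
18 | 2-(2-carboxy-3-hydroxy-5-methylphenoxy)-4-chloro-3-hydroxy-5-methoxybenzoic acid | COc1cc(C(=O)O)c(Oc2cc(C)cc(O)c2C(=O)O)c(O)c1Cl | target

## Step count and least certain steps

Total: 12 steps. Longest linear sequence: 11 steps (steps 1 to 3 and 5 to 12, from 1); step 4 is a one-step side branch.

**Step 5 (key step).**
- **Risk:** The enolate of 5 may acylate its own ring B ester (Dieckmann closure to a benzofuranone) before it meets the enone. The enone may also be used up by self-condensation through its methyl enolate, or by deprotonation at the acetal carbon.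
- **Fallback:** The two bond formations are separated, setting out from 5. LiN(SiMe3)2 with Me3SiCl present in THF at −78 °C should give the silyl ketene acetal tert-butyl 2-(benzyloxy)-6-{[2-methoxy-2-(trimethylsilyloxy)ethenyl]oxy}-4-methylbenzoate F1 (E/Z mixture), a neutral nucleophile that cannot attack the ring B ester. Fluoride-catalysed Mukaiyama–Michael addition of F1 to 8 (Bu4NF cat., THF, −78 °C, aqueous work-up) should give keto ester 9, now isolated. Treating 9 with t-BuOK in THF then generates only the ketone enolate for the Claisen closure, and the route is rejoined at 10.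

**Step 7.**
- **Risk:** Positive chlorine may be transferred from the dichlorodione to the electron-rich ring B instead of to C2 or C4. The acetal may be lost before aromatisation, which would open a β-elimination of the ring B phenol from C4. Prolonged hot acid may also cleave the benzyl ether.
- **Fallback:** A mixed-halogen sequence sets out from 10. One equivalent of NCS should give the monochlorodione tert-butyl 2-(benzyloxy)-6-{[3-chloro-6-(dimethoxymethyl)-2,4-dioxocyclohexyl]oxy}-4-methylbenzoate F2. NBS then gives tert-butyl 2-(benzyloxy)-6-{[3-bromo-3-chloro-6-(dimethoxymethyl)-2,4-dioxocyclohexyl]oxy}-4-methylbenzoate F3. In F3 bromine is the halogen that migrates and leaves, so dehydrobromination (LiBr, DMF, 40 to 50 °C) should proceed well below the temperature needed for the dichloride. It gives arene 12, which is isolated and then converted to 13 by the aqueous CF3CO2H treatment of step 7.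

**Step 8.**
- **Risk:** The hindered 2,6-disubstituted acid may rearrange from the O-acylisourea to an N-acylurea, or esterify between molecules through the C1 hydroxyl, instead of closing the seven-membered ring.
- **Fallback:** An acylium-type closure sets out from 13. (CF3CO)2O in CF3CO2H–CH2Cl2 (0 °C to rt) activates the di-ortho-oxygenated acid as its mixed anhydride, which closes onto the C5 hydroxyl. The C1 hydroxyl is transiently acylated, giving 1-(benzyloxy)-9-chloro-6-formyl-3-methyl-11-oxo-11H-dibenzo[b,e][1,4]dioxepin-8-yl 2,2,2-trifluoroacetate F4. Brief aqueous NaHCO3–THF treatment cleaves the labile trifluoroacetate and returns to the route at 14.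

**Step 11.**
- **Risk:** Debenzylation may be incomplete because the free acid ties up the Lewis acid, or the C1 methyl ether may be cleaved as well if the temperature rises.
- **Fallback:** The order of the last two steps is reversed and the method changed, setting out from 16. LiOH in THF–H2O opens the lactone to 2-[3-(benzyloxy)-2-carboxy-5-methylphenoxy]-4-chloro-3-hydroxy-5-methoxybenzoic acid F5. Hydrogenolysis (H2, Pd/C, EtOAc, rt, short reaction time, no base) then removes the benzyl group and reaches target 18 directly. The risk accepted there is reductive loss of chlorine, which the acidic substrate and the hindered, electron-rich position of the chlorine should limit.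

## Further compounds

F1 | step 5 | tert-butyl 2-(benzyloxy)-6-{[2-methoxy-2-(trimethylsilyloxy)ethenyl]oxy}-4-methylbenzoate (E/Z mixture) | COC(O[Si](C)(C)C)=COc1cc(C)cc(OCc2ccccc2)c1C(=O)OC(C)(C)C
F2 | step 7 | tert-butyl 2-(benzyloxy)-6-{[3-chloro-6-(dimethoxymethyl)-2,4-dioxocyclohexyl]oxy}-4-methylbenzoate (diastereomer mixture) | COC(OC)C1CC(=O)C(Cl)C(=O)C1Oc1cc(C)cc(OCc2ccccc2)c1C(=O)OC(C)(C)C
F3 | step 7 | tert-butyl 2-(benzyloxy)-6-{[3-bromo-3-chloro-6-(dimethoxymethyl)-2,4-dioxocyclohexyl]oxy}-4-methylbenzoate (diastereomer mixture) | COC(OC)C1CC(=O)C(Cl)(Br)C(=O)C1Oc1cc(C)cc(OCc2ccccc2)c1C(=O)OC(C)(C)C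
F4 | step 8 | 1-(benzyloxy)-9-chloro-6-formyl-3-methyl-11-oxo-11H-dibenzo[b,e][1,4]dioxepin-8-yl 2,2,2-trifluoroacetate | O=Cc1cc(OC(=O)C(F)(F)F)c(Cl)c2c1Oc1cc(C)cc(OCc3ccccc3)c1C(=O)O2
F5 | step 11 | 2-[3-(benzyloxy)-2-carboxy-5-methylphenoxy]-4-chloro-3-hydroxy-5-methoxybenzoic acid | COc1cc(C(=O)O)c(Oc2cc(C)cc(OCc3ccccc3)c2C(=O)O)c(O)c1Cl
A1 | alternative 1 | [4-(benzyloxy)-3-chloro-2,8-dimethoxy-6-methyl-9H-xanthen-9-yl]methanol (racemic) | COc1cc2C(CO)c3c(OC)cc(C)cc3Oc2c(OCc2ccccc2)c1Cl
A2 | alternative 1 | 4-(benzyloxy)-3-chloro-2,9-dimethoxy-7-methyldibenzo[b,f]oxepine | COc1cc2C=Cc3c(OC)cc(C)cc3Oc2c(OCc2ccccc2)c1Cl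
A3 | alternative 2 | methyl 4-[2-(benzyloxy)-3-chloro-4-methoxy-6-(methoxycarbonyl)phenoxy]-6-methyl-2-oxo-2H-pyran-3-carboxylate | COC(=O)C1=C(Oc2c(C(=O)OC)cc(OC)c(Cl)c2OCc2ccccc2)C=C(C)OC1=O
A4 | alternative 2 | 1,1-dimethoxyethene | C=C(OC)OC
A5 | alternative 2 | methyl 2-[2-(benzyloxy)-3-chloro-4-methoxy-6-(methoxycarbonyl)phenoxy]-6-methoxy-4-methylbenzoate | COc1cc(C(=O)OC)c(Oc2cc(C)cc(OC)c2C(=O)OC)c(OCc2ccccc2)c1Cl
A6 | alternative 3 | 3-methylcyclobut-2-en-1-one | CC1=CC(=O)C1
A7 | alternative 3 | 2-[3-(benzyloxy)-4-chloro-2-({3-[(tert-butyldimethylsilyl)oxy]prop-1-yn-1-yl}oxy)-5-methoxyphenyl]-1,3-dioxolane | COc1cc(C2OCCO2)c(OC#CCO[Si](C)(C)C(C)(C)C)c(OCc2ccccc2)c1Cl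
A8 | alternative 3 | 3-[2-(benzyloxy)-3-chloro-6-(1,3-dioxolan-2-yl)-4-methoxyphenoxy]-2-{[(tert-butyldimethylsilyl)oxy]methyl}-5-methylphenol | COc1cc(C2OCCO2)c(Oc2cc(C)cc(O)c2CO[Si](C)(C)C(C)(C)C)c(OCc2ccccc2)c1Cl
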